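## Structural features

The target is a labdane. Labdane numbering is used throughout for the tricyclic compounds: decalin C1–C10, chain C11–C16, C17 on C8, C18/C19 on C4, C20 on C10; β is the face of C20, α the opposite face. Its configuration is (4S,5R,6S,8R,9S,10S,13R).

A trans-decalin (rings A/B) carries a γ-lactone from C19 (axial on C4) to O-6β. A tetrahydrofuran (O–C9–C11–C12–C13) is spiro-fused to ring B at C9 and to a second γ-lactone (C13–C14–C15(=O)–O–C16) at C13. Six of the seven stereocentres are contiguous (C4–C5–C6 and C8–C9–C10); C13 stands alone across the ether oxygen.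

Ring B bears oxygen on four consecutive carbons: C6 (lactone O), C7 (ketone), C8 (tertiary acetate, β) and C9 (tertiary ether, α). C8, C9 and C10 are three adjacent fully substituted carbons, with O-8 and O-9 trans-diaxial.

Fragile groups are the β-alkoxy lactone at C13 (base opens it by β-elimination and scrambles C13), the tertiary α-acetoxy ketone (acyl shift, α-ketol shift) and both lactones (hard nucleophiles).

The real difficulty is twofold. First, the β face of ring B is screened by axial C20 and by the C19–O6 bridge. An electrophilic oxygen at C8 or a carbon nucleophile at a C9 ketone would therefore enter from α and give the wrong C8–O and C9–C11 sense. Second, C13 has no neighbour that could control it.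

The key step exploits this pattern. C6–C9 with their four oxygens plus C10–CH3 are the substitution pattern of 2,3-dimethoxy-5-methylbenzoquinone. If O-8 comes in with the quinone, the two bonds still missing at the C8/C9 diad are O13→C9 and C17→C8. Both must form on the open α face, so they are made together on a C8=C9 enone. C13 is brought in from malic acid with its C–O bond never broken.

## Logic of the disconnections

27 ⇒ 26. The acyl C–O bond of the C8 acetate is cut, so that O-8 carries a methyl group in 26. O-8 must be in place before C17 is introduced, and an α-acyloxy ketone would not survive enolate chemistry (acyl shift). The forward step has to cleave O–CH3 while leaving the C8–O bond (retention) and the bis-tertiary ether intact.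

26 ⇒ 23 (key). The ring bond C9–O of the tetrahydrofuran and the C8–C17 bond are cut together. This removes two adjacent fully substituted stereocentres and the spiro ring, and leaves the planar 8-methoxy-Δ8(9)-7-ketone 23 with a free C13 hydroxyl. In one sentence, the route is a tandem oxa-Michael spirocyclisation and C8-methylation of 23. The forward step needs the alkoxide to add to C9 faster than any proton transfer, carbon rather than oxygen methylation from the α face, and no enolisation of the side-chain lactone.

23 ⇒ 21 ⇒ 20. The acyl–oxygen bond C15–O16 is cut and C15 is traced back to the inner carbon of a terminal vinyl group; O-13 and O-16 are tied as an acetonide. The side chain has to pass through an organometallic stage, which a lactone would not survive. The forward steps need oxidative cleavage of a monosubstituted alkene beside the enol-ether enone, with the 13,16-diol masked until periodate is gone.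

20 ⇒ 9 + 16. The C9–C11 bond is cut, and the C7 ketone/C8=C9 unit is traced back to a C9 ketone with a C7 enol ether (1,3-carbonyl transposition). C9 of 9 is the only ketone carbon, so the union is a 1,2-addition. The forward step needs attack at neopentyl C9 in the presence of the C19 lactone, and an acid step that spares the acetonide.

9 ⇒ 7 ⇒ 6. The lactone bond O6–C19 and the C6–H bond are cut (7, through 8), then the C2–H/C3–H bonds (6). C6 is the less hindered of two electronically equal carbonyls. The forward reduction must choose C6 over C9 and deliver hydride from the α face so that O-6 is β and can reach the axial ester.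

6 ⇒ 3. The C4–C18 bond is cut and the C5 configuration is released. In the dienediolate both C4 and C5 are trigonal and C20 is the only group out of plane. One operation then gives the C4 quaternary centre and the trans ring fusion from the cis adduct. The forward step needs methylation at C4 only.

3 ⇒ 1 + 2. The bonds C1–C10 and C4–C5 of ring A are cut. 1 already holds C5–C10 with every ring-B oxygen, and 2 holds C1–C4 with C19. The forward Diels–Alder reaction must be site-selective (C5=C10, not C7=C8), regioselective, endo and enantioselective at C10.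

16 ⇒ 15 ⇒ 14 ⇒ 13 ⇒ 11 ⇒ 10. The C13–C14 bond is cut. C11 and C16 are traced to the two carboxyl carbons of 10, and O-13 to its hydroxyl. C13 is a tertiary carbinol carbon with three CH2 arms, which is an α-alkylated malic acid. The forward sequence needs alkylation with retention and a 1,2-selective acetonide.

## Other disconnections considered

Alternative 1: (the first that comes to mind) Cut C13–O9 and the C15 carbonyl along the biogenetic line. The forward key step is acid- or oxidant-induced addition of the 9α-hydroxyl of the 3-furyl labdane A1 to furan C13, giving the spiro dihydrofuran A2, followed by oxidation at C15. The chosen plan is preferred for three reasons. C13 would form in a reversible addition whose nearest stereocentre is C9 across the oxygen, so both C13 epimers are to be expected. A1 already contains the whole C8/C9/C10 problem: the 8β-acetoxy/9α-hydroxy trans pair, and a side chain that a 9-ketone would accept from the α face. The hardest part is thus only postponed, and the route is longer.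

Alternative 2: Cut O16–C15 as a late single-atom (oxygen) insertion. The forward key step is a Baeyer–Villiger oxidation of the C13-spiro cyclobutanone A3, made from the exocyclic enol ether A4 by ketene [2+2] cycloaddition and dechlorination. The reagent must choose one of two CH2 groups. These differ only through C9, four bonds away, so the choice rests entirely on a catalyst, on a 3,3-disubstituted cyclobutanone and beside a second ketone at C7. A4 still needs the C8/C9 diad solved first, and the sequence costs about four more steps than taking C13 from the chiral pool.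

Alternative 3: Cut C9–O with ring B as an arene. The forward key step is para-oxidative spiro-etherification of phenol A5 to dienone A6, followed by a Diels–Alder reaction of A6 with 2 for ring A. The two enone arms of A6 differ only through remote C13, so nothing decides which arm reacts and hence the C9 configuration. A β-methyl dienone with an electron-poor diene is an unreactive pair, and Lewis acid activation invites dienone–phenol rearrangement. O-7 and O-8 would then have to be added by electrophilic oxidation, which comes from the α face and gives the wrong C8 centre.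

Key step: step 13

Assumption 1: the oxazaborolidinium catalyst from (R)-α,α-diphenylprolinol is taken to give the (10S) adduct 3; if the sense of induction is the opposite, its enantiomer is used.
Assumption 2: small electrophiles and protecting reagents (iodomethane, allyl bromide, pivalaldehyde, 2,2-dimethoxypropane, iodine, acetic anhydride) are treated as reagents and carry no compound number.

## Route

Step 1
Reactants: 1 2,3-dimethoxy-5-methyl-1,4-benzoquinone; 2 methyl (2E)-penta-2,4-dienoate
Product: 3 methyl (1R,4aS,8aR)-6,7-dimethoxy-4a-methyl-5,8-dioxo-1,4,4a,5,8,8a-hexahydronaphthalene-1-carboxylate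
Conditions: 2 (2 equiv), oxazaborolidinium triflimide from (R)-α,α-diphenylprolinol, o-tolylboronic acid and Tf2NH (20 mol %), CH2Cl2, −78 → −20 °C
Reagents that add atoms: none
Why: Catalytic enantioselective Diels–Alder reaction: boron binds the C6 carbonyl of 1 (the one next to C5–H), so only C5=C10 reacts (C7=C8 is tetrasubstituted and deactivated by two methoxy groups) and the unsubstituted diene terminus C1 bonds to C10, β to the activated carbonyl. The endo transition state gives the cis-fused adduct with the ester trans to H-5, and the catalyst-controlled face sets C10 (S), the one centre of 3 kept unchanged to the target.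

Step 2
Reactants: 3
Product: 6 methyl (1S,4aS,8aR)-6,7-dimethoxy-1,4a-dimethyl-5,8-dioxo-1,4,4a,5,8,8a-hexahydronaphthalene-1-carboxylate, via dilithium dienediolate 4 (not isolated), via lithium enolate 5 (not isolated)
Conditions: LDA (2.2 equiv), THF, −78 °C; MeI (1.05 equiv), −78 → −40 °C; MeOH, −78 → 0 °C; aq. NH4Cl
Reagents that add atoms: iodomethane, CI
Why: Dianion alkylation: removal of H-5 and H-4 gives the conjugated dienediolate 4, whose more basic ester-enolate carbon C4 is methylated first; C20 is the only group out of the plane of 4, so MeI enters anti to it (4α-CH3, 4β-CO2Me). Protonation of 5 at C5 under equilibrating conditions (LiOMe/MeOH) should give the trans ring fusion (5α-H), the more stable arrangement of a 6-oxo-10-methyl decalin.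

Step 3
Reactants: 6
Product: 7 methyl (1S,4aS,8aR)-6,7-dimethoxy-1,4a-dimethyl-5,8-dioxo-1,2,3,4,4a,5,8,8a-octahydronaphthalene-1-carboxylate
Conditions: H2 (1 atm), 5% Pd/C, EtOAc, rt
Reagents that add atoms: none
Why: Heterogeneous hydrogenation of the cis-disubstituted C2=C3 bond; the tetrasubstituted, donor-substituted C7=C8 bond and the carbonyl groups should not react at 1 atm, and no stereocentre is formed.

Step 4
Reactants: 7
Product: 9 (4S,5R,6S,10S)-7,8-dimethoxy-9-oxo-11,12,13,14,15,16,17-heptanorlabd-7-en-19,6-olide, via 6β-hydroxy methyl ester 8 (not isolated)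
Conditions: NaBH4 (1 equiv), CeCl3·7H2O (1.1 equiv), MeOH, −40 °C; then NaOMe (0.3 equiv), 0 °C → rt
Reagents that add atoms: none
Why: Luche 1,2-reduction: both ketones are vinylogous ester carbonyls but C9 is neopentyl, so hydride attacks C6, and from the α face because the β face is blocked by axial C20 and the axial ester (6β-OH). The axial 6β-alkoxide sits 1,3-diaxial to the ester and closes the γ-lactone under methoxide with loss of methanol; the medium is kept basic because the allylic 6-hydroxy enol ether is acid-labile.

Step 5
Reactants: 10 (S)-malic acid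
Product: 11 2-[(2S,4S)-2-tert-butyl-5-oxo-1,3-dioxolan-4-yl]acetic acid
Conditions: pivalaldehyde (2 equiv), TsOH·H2O (cat.), H2SO4 (cat.), pentane, reflux, Dean–Stark; recrystallisation
Reagents that add atoms: pivalaldehyde, CC(C)(C)C=O
Why: Acid-catalysed acetalisation of the α-hydroxy acid unit gives the 1,3-dioxolan-4-one; the cis isomer is thermodynamically favoured and is purified by crystallisation, and its acetal carbon stores the configuration of the future C13 (self-regeneration of stereocentres).

Step 6
Reactants: 11
Product: 13 2-[(2S,4S)-2-tert-butyl-5-oxo-4-(prop-2-en-1-yl)-1,3-dioxolan-4-yl]acetic acid, via dilithium enolate carboxylate 12 (not isolated)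
Conditions: LiHMDS (2.1 equiv), THF, −78 °C; allyl bromide (1.5 equiv), −78 → −30 °C; 1 M HCl work-up
Reagents that add atoms: allyl bromide, C=CCBr
Why: Enolate alkylation: the dioxolanone enolate 12, trigonal at the future C13, is attacked by allyl bromide on the face opposite to the tert-butyl group, so allyl takes the place of H with overall retention and the future C13 becomes quaternary.

Step 7
Reactants: 13
Product: 14 (2S)-2-(prop-2-en-1-yl)butane-1,2,4-triol
Conditions: LiAlH4 (4 equiv), THF, 0 °C → reflux; aq. NaOH work-up
Reagents that add atoms: none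
Why: Hydride reduction of the carboxylic acid and of the acylal carbonyl; collapse of the hemiacetal releases pivalaldehyde (reduced to neopentyl alcohol) and leaves the tertiary C13–O bond untouched.

Step 8
Reactants: 14
Product: 15 2-[(4S)-2,2-dimethyl-4-(prop-2-en-1-yl)-1,3-dioxolan-4-yl]ethan-1-ol
Conditions: 2,2-dimethoxypropane (3 equiv), PPTS (5 mol %), acetone, rt
Reagents that add atoms: 2,2-dimethoxypropane, COC(C)(C)OC
Why: Acetonide formation under thermodynamic control gives the five-membered dioxolane of the 1,2-diol in preference to the six-membered acetal of the 1,3-diol, which leaves the primary C11 hydroxyl free.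

Step 9
Reactants: 15
Product: 16 (4S)-4-(2-iodoethyl)-2,2-dimethyl-4-(prop-2-en-1-yl)-1,3-dioxolane
Conditions: I2 (1.3 equiv), PPh3 (1.3 equiv), imidazole (2 equiv), CH2Cl2, 0 °C → rt
Reagents that add atoms: iodine, II
Why: Appel-type iodination of the primary alcohol by SN2 displacement of the alkoxyphosphonium ion; no stereocentre is involved.

Step 10
Reactants: 16 (4S)-4-(2-iodoethyl)-2,2-dimethyl-4-(prop-2-en-1-yl)-1,3-dioxolane; 9 (4S,5R,6S,10S)-7,8-dimethoxy-9-oxo-11,12,13,14,15,16,17-heptanorlabd-7-en-19,6-olide
Product: 20 (4S,5R,6S,10S)-9-{2-[(4R)-2,2-dimethyl-4-(prop-2-en-1-yl)-1,3-dioxolan-4-yl]ethyl}-8-methoxy-7-oxo-11,12,13,14,15,16,17-heptanorlabd-8-en-19,6-olide, via alkyllithium 17 (not isolated), via alkylcerium dichloride 18 (not isolated), via tertiary carbinol 19 (not isolated)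
Conditions: 16 (1.6 equiv), t-BuLi (3.2 equiv), Et2O, −78 °C; CeCl3 (1.7 equiv), THF, −78 °C; 9, −78 °C; then 0.5 M aq. HCl, THF, 0 °C, 15 min
Reagents that add atoms: water, O
Why: Iodine–lithium exchange and transmetalation give an organocerium reagent (kept at −78 °C because 17 is a 5-hexenyl-type lithium) that adds 1,2 to C9, the only ketone of 9; cerium lowers basicity and attack on the hindered lactone. Mild acid ionises the tertiary allylic carbinol 19 to the C9/C7 allyl–oxocarbenium ion, water adds at C7 and methanol is lost (Stork–Danheiser transposition), which places the ketone at C7 and the C8=C9 enol ether in conjugation; the C9 configuration of 19 is erased and the acetonide should survive the short cold acid treatment.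

Step 11
Reactants: 20
Product: 21 (4S,5R,6S,10S)-9-{2-[(4R)-2,2-dimethyl-4-(2-oxoethyl)-1,3-dioxolan-4-yl]ethyl}-8-methoxy-7-oxo-11,12,13,14,15,16,17-heptanorlabd-8-en-19,6-olide
Conditions: OsO4 (2 mol %), NaIO4 (4 equiv), 2,6-lutidine (2 equiv), dioxane/H2O (3:1), rt
Reagents that add atoms: sodium periodate, [Na+].[O-]I(=O)(=O)=O
Why: Lemieux–Johnson oxidation: OsO4 should dihydroxylate the monosubstituted terminal alkene much faster than the tetrasubstituted, conjugated C8=C9 enol ether, and periodate cleaves the diol to the C15 aldehyde; the 13,16-diol is still masked as the acetonide and cannot be cleaved.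

Step 12
Reactants: 21
Product: 23 (4S,5R,6S,10S,13R)-13-hydroxy-8-methoxy-7-oxo-17-norlabd-8-ene-19,6:15,16-diolide, via lactol 22 (not isolated)
Conditions: AcOH/H2O (4:1), 40 °C; evaporate; TEMPO (10 mol %), PhI(OAc)2 (1.5 equiv), CH2Cl2, rt
Reagents that add atoms: none
Why: Aqueous acetic acid removes the acetonide and the freed primary C16 hydroxyl closes onto the aldehyde to the five-membered lactol 22; TEMPO/PhI(OAc)2 oxidises the lactol to the γ-lactone, while the tertiary C13 hydroxyl cannot be oxidised.

Step 13
Reactants: 23
Product: 26 (4S,5R,6S,8R,9S,10S,13R)-9,13-epoxy-8-methoxy-7-oxolabdane-19,6:15,16-diolide, via potassium alkoxide 24 (not isolated), via potassium enolate 25 (not isolated)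
Conditions: KHMDS (1.05 equiv), THF, −78 → −30 °C; MeI (5 equiv), −78 → 0 °C
Reagents that add atoms: iodomethane, CI
Why: One equivalent of amide base removes only the C13 hydroxyl proton (O–H transfer is far faster than any C–H deprotonation); alkoxide 24 adds to C9 of the 8-methoxy enone and the resulting α-methoxy enolate 25 is methylated at C8. The closest known reaction type is tandem conjugate addition/enolate alkylation (vicinal difunctionalisation of an enone), here with a tethered alkoxide as donor, that is, an intramolecular oxa-Michael addition. The tetrahydrofuran closes 5-exo-trig, the C11–C12 tether holding the oxygen over C9 while C8 stays outside the new ring. C9: oxygen enters axially on the α face, anti to axial C20, and since the addition is reversible the epimer with axial O and equatorial C11 (the smaller group axial) should accumulate in any case. C8: MeI attacks the enolate from the α face because the β face is closed by syn-axial C20 and by the C19–O6 lactone bridge, so the methoxy group is left β and trans-diaxial to O-9. C13 is carried through unchanged because its C–O bond is never broken and the enolate is formed by the addition itself, not by an external base that could deprotonate C14 of the side-chain lactone. The step needs carbon rather than oxygen methylation (potassium enolate, MeI, THF) and addition faster than γ-deprotonation at C11; both are favoured by the intramolecular five-membered closure, and the enolate should be much more stable than the tertiary alkoxide. Once C8 is quaternary the product cannot revert by retro-Michael cleavage.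

Step 14
Reactants: 26
Product: 27 (4S,5R,6S,8R,9S,10S,13R)-8-acetoxy-9,13-epoxy-7-oxolabdane-19,6:15,16-diolide (CNP0259020.1)
Conditions: Ac2O, FeCl3 (0.3 equiv), 0 °C → rt
Reagents that add atoms: acetic anhydride, CC(=O)OC(C)=O
Why: Lewis acid-mediated acetolysis of a methyl ether: the exposed methoxy oxygen is acylated and the methyl group is removed by SN2 attack of chloride or acetate, because ionisation at C8 would give a tertiary cation α to the C7 ketone; the C8–O bond therefore stays intact (retention). The ether oxygen between quaternary C9 and C13 should be too hindered to be acylated.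

## Compound list

1 | 2,3-dimethoxy-5-methyl-1,4-benzoquinone (coenzyme Q0) | COC1=C(OC)C(=O)C(C)=CC1=O | starting material
2 | methyl (2E)-penta-2,4-dienoate | C=C/C=C/C(=O)OC | starting material
3 | methyl (1R,4aS,8aR)-6,7-dimethoxy-4a-methyl-5,8-dioxo-1,4,4a,5,8,8a-hexahydronaphthalene-1-carboxylate (cis-fused; labdane numbering 4α-CO2Me, 5β-H, 10β-CH3) | COC1=C(OC)C(=O)[C@@H]2[C@H](C(=O)OC)C=CC[C@]2(C)C1=O | intermediate
4 | dilithium dienediolate of 3 (ester enolate C4=C19 and ketone enolate C5=C6) | COC1=C(OC)C([O-])=C2C(=C([O-])OC)C=CC[C@]2(C)C1=O.[Li+].[Li+] | intermediate (not isolated)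
5 | lithium C5=C6 enolate of the 4α-methyl-4β-methoxycarbonyl compound | COC1=C(OC)C([O-])=C2[C@@](C)(C(=O)OC)C=CC[C@]2(C)C1=O.[Li+] | intermediate (not isolated)
6 | methyl (1S,4aS,8aR)-6,7-dimethoxy-1,4a-dimethyl-5,8-dioxo-1,4,4a,5,8,8a-hexahydronaphthalene-1-carboxylate (trans-fused; 4α-CH3, 4β-CO2Me, 5α-H) | COC1=C(OC)C(=O)[C@H]2[C@@](C)(C(=O)OC)C=CC[C@]2(C)C1=O | intermediate
7 | methyl (1S,4aS,8aR)-6,7-dimethoxy-1,4a-dimethyl-5,8-dioxo-1,2,3,4,4a,5,8,8a-octahydronaphthalene-1-carboxylate | COC1=C(OC)C(=O)[C@H]2[C@@](C)(C(=O)OC)CCC[C@]2(C)C1=O | intermediate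
8 | methyl (4S,5R,6S,10S)-6-hydroxy-7,8-dimethoxy-9-oxo-11,12,13,14,15,16,17-heptanorlabd-7-en-19-oate (6β-OH) | COC1=C(OC)[C@@H](O)[C@H]2[C@@](C)(C(=O)OC)CCC[C@]2(C)C1=O | intermediate (not isolated)
9 | (4S,5R,6S,10S)-7,8-dimethoxy-9-oxo-11,12,13,14,15,16,17-heptanorlabd-7-en-19,6-olide (19,6β-lactone) | COC1=C(OC)C(=O)[C@@]2(C)CCC[C@]3(C)C(=O)O[C@H]1[C@H]23 | intermediate
10 | (S)-malic acid | O[C@@H](CC(=O)O)C(=O)O | starting material
11 | 2-[(2S,4S)-2-tert-butyl-5-oxo-1,3-dioxolan-4-yl]acetic acid (cis) | CC(C)(C)[C@H]1O[C@@H](CC(=O)O)C(=O)O1 | intermediate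
12 | dilithium enolate carboxylate of 11 | CC(C)(C)[C@H]1OC(CC(=O)[O-])=C([O-])O1.[Li+].[Li+] | intermediate (not isolated)
13 | 2-[(2S,4S)-2-tert-butyl-5-oxo-4-(prop-2-en-1-yl)-1,3-dioxolan-4-yl]acetic acid (allyl trans to tert-butyl) | CC(C)(C)[C@H]1O[C@@](CC=C)(CC(=O)O)C(=O)O1 | intermediate
14 | (2S)-2-(prop-2-en-1-yl)butane-1,2,4-triol | C=CC[C@@](O)(CO)CCO | intermediate
15 | 2-[(4S)-2,2-dimethyl-4-(prop-2-en-1-yl)-1,3-dioxolan-4-yl]ethan-1-ol | C=CC[C@]1(CCO)COC(C)(C)O1 | intermediate
16 | (4S)-4-(2-iodoethyl)-2,2-dimethyl-4-(prop-2-en-1-yl)-1,3-dioxolane | C=CC[C@]1(CCI)COC(C)(C)O1 | intermediate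
17 | alkyllithium from 16 (lithium in place of iodine) | C=CC[C@]1(CC[Li])COC(C)(C)O1 | intermediate (not isolated)
18 | alkylcerium dichloride from 17 | C=CC[C@]1(CC[Ce](Cl)Cl)COC(C)(C)O1 | intermediate (not isolated)
19 | (4S,5R,6S,10S)-9-{2-[(4R)-2,2-dimethyl-4-(prop-2-en-1-yl)-1,3-dioxolan-4-yl]ethyl}-9-hydroxy-7,8-dimethoxy-11,12,13,14,15,16,17-heptanorlabd-7-en-19,6-olide (C9 epimers, inconsequential) | COC1=C(OC)C(O)(CC[C@@]4(CC=C)COC(C)(C)O4)[C@@]2(C)CCC[C@]3(C)C(=O)O[C@H]1[C@H]23 | intermediate (not isolated)
20 | (4S,5R,6S,10S)-9-{2-[(4R)-2,2-dimethyl-4-(prop-2-en-1-yl)-1,3-dioxolan-4-yl]ethyl}-8-methoxy-7-oxo-11,12,13,14,15,16,17-heptanorlabd-8-en-19,6-olide | COC1=C(CC[C@@]4(CC=C)COC(C)(C)O4)[C@@]2(C)CCC[C@]3(C)C(=O)O[C@H](C1=O)[C@H]23 | intermediate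
21 | (4S,5R,6S,10S)-9-{2-[(4R)-2,2-dimethyl-4-(2-oxoethyl)-1,3-dioxolan-4-yl]ethyl}-8-methoxy-7-oxo-11,12,13,14,15,16,17-heptanorlabd-8-en-19,6-olide | COC1=C(CC[C@@]4(CC=O)COC(C)(C)O4)[C@@]2(C)CCC[C@]3(C)C(=O)O[C@H](C1=O)[C@H]23 | intermediate
22 | (4S,5R,6S,10S,13R)-13,15-dihydroxy-15,16-epoxy-8-methoxy-7-oxo-17-norlabd-8-en-19,6-olide (lactol, C15 epimers) | COC1=C(CC[C@]4(O)COC(O)C4)[C@@]2(C)CCC[C@]3(C)C(=O)O[C@H](C1=O)[C@H]23 | intermediate (not isolated)
23 | (4S,5R,6S,10S,13R)-13-hydroxy-8-methoxy-7-oxo-17-norlabd-8-ene-19,6:15,16-diolide | COC1=C(CC[C@]4(O)COC(=O)C4)[C@@]2(C)CCC[C@]3(C)C(=O)O[C@H](C1=O)[C@H]23 | intermediate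
24 | potassium C13 alkoxide of 23 | COC1=C(CC[C@]4([O-])COC(=O)C4)[C@@]2(C)CCC[C@]3(C)C(=O)O[C@H](C1=O)[C@H]23.[K+] | intermediate (not isolated)
25 | potassium C7=C8 enolate of the 9α,13-epoxy-8-methoxy-7-ketone | COC1=C([O-])[C@H]2OC(=O)[C@@]3(C)CCC[C@@](C)([C@@H]23)[C@@]12CC[C@@]1(COC(=O)C1)O2.[K+] | intermediate (not isolated)
26 | (4S,5R,6S,8R,9S,10S,13R)-9,13-epoxy-8-methoxy-7-oxolabdane-19,6:15,16-diolide (8β-OMe, 8α-CH3, 9α-O) | CO[C@@]1(C)C(=O)[C@H]2OC(=O)[C@@]3(C)CCC[C@@](C)([C@@H]23)[C@@]12CC[C@@]1(COC(=O)C1)O2 | intermediate
27 | (4S,5R,6S,8R,9S,10S,13R)-8-acetoxy-9,13-epoxy-7-oxolabdane-19,6:15,16-diolide (CNP0259020.1) | CC(=O)O[C@@]1(C)C(=O)[C@H]2OC(=O)[C@@]3(C)CCC[C@@](C)([C@@H]23)[C@@]12CC[C@@]1(COC(=O)C1)O2 | target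

## Step count and least certain steps

Total: 14 steps (steps 1–4 for the core, steps 5–9 for the side chain, steps 10–14 after the union). Longest linear sequence: 10 steps (steps 5–14, from (S)-malic acid); the core branch from 1 is 9 steps.

Step 13 (key step). The conjugate addition may revert, after which the open tertiary alkoxide is O-methylated. A proton may pass from C11 to the alkoxide, followed by deconjugative methylation. A proton may also pass from C14 of the side-chain lactone to the enolate, followed by β-elimination of O-9, which would scramble C13. All three are proton-transfer or reversal processes that compete with a slow methylation at a very crowded carbon. The fallback separates ring closure from enolate formation and uses no strong base. It sets out from 23: camphorsulfonic acid in CH2Cl2 closes the ring by acid-catalysed oxa-Michael addition to (13R)-9α,13-epoxy-8α-methoxy-7-oxo-17-norlabdane-19,6β:15,16-diolide F1 (the other C8 epimer would converge). Soft enolisation with TMSOTf/Et3N goes towards C8, because H-6 is equatorial and next to the lactone bridge, and gives the 7-trimethylsilyl enol ether F2. Fluoride-promoted methylation (MeI, anhydrous tetrabutylammonium difluorotriphenylsilicate) from the α face then comes back to the route at 26.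

Step 1. The cycloaddition may be too slow, since a doubly methoxy-substituted quinone meets an electron-poor diene; an uncatalysed or wrongly oriented pathway would then erode regio- and enantioselectivity. The fallback changes the diene. It sets out from 1: (2E)-penta-2,4-dien-1-ol is silylated to tert-butyl(dimethyl)[(2E)-penta-2,4-dien-1-yloxy]silane F3, an electron-richer 1-alkyl diene with the same orientation preference. Under the same catalysis this gives the cis-fused silyloxymethyl adduct F4. TBAF gives the primary alcohol F5, Jones oxidation the carboxylic acid F6, and trimethylsilyldiazomethane returns to the route at 3.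

Step 2. The dienediolate may be methylated at C5 or on oxygen, or twice, because both carbons of the dianion are nucleophilic; the C5 equilibration may also stop short. The fallback sets C4 on a lactone enolate that has only one open face. It sets out from 3: hydrogenation gives the cis-fused dihydro diketo ester F7, and DBU epimerises C5 to the trans-fused diketo ester F8 (ester equatorial, 4α). Luche reduction gives the 6β-hydroxy 4α-ester F9. Sodium methoxide in hot methanol epimerises C4 through the ester enolate and drains the 4β-epimer as the 18-nor lactone F10 (4α-H). LDA and MeI methylate the lactone enolate from the α face, the only one open in the bridged tricycle, and return to the route at 9. Steps 2–4 are bypassed.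

Step 10. The organometallic reagent may add to the C19 lactone carbonyl, or enolise the substrate, in place of attack at neopentyl C9; it may also cyclise (5-hexenyl type) if the temperature rises. The fallback postpones lactone closure so that C19 is a hindered, less electrophilic methyl ester during the addition. It sets out from 7: Luche reduction without added base gives 8, which is isolated and silylated (TESOTf, 2,6-lutidine) to the 6β-triethylsilyl ether F11. Organocerium 18 adds to C9 to give the tertiary carbinol F12. Aqueous HCl in THF effects transposition and desilylation to the 6β-hydroxy ester enone F13, which lactonises on gentle warming with PPTS in toluene and comes back to the route at 20.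

Step 14. Under the Lewis acid the bis-tertiary tetrahydrofuran ether or the β-alkoxy lactone at C13 may ionise faster than the methoxy group is acylated, because both can give tertiary cations. The fallback is oxidative and uses no Lewis acid. It sets out from 26: catalytic RuCl3 with NaIO4 oxidises the O–CH3 group, the only C–H next to an ether oxygen in the molecule, to the 8β-formate F14. NaHCO3 in methanol gives the tertiary 8β-alcohol F15, and Ac2O with DMAP comes back to the route at 27.

## Further compounds

F1 | step 13 | (13R)-9α,13-epoxy-8α-methoxy-7-oxo-17-norlabdane-19,6β:15,16-diolide (8β-H) | CO[C@@H]1C(=O)[C@H]2OC(=O)[C@@]3(C)CCC[C@@](C)([C@@H]23)[C@@]12CC[C@@]1(COC(=O)C1)O2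
F2 | step 13 | (13R)-9α,13-epoxy-8-methoxy-7-(trimethylsilyloxy)-17-norlabd-7-ene-19,6β:15,16-diolide | COC1=C(O[Si](C)(C)C)[C@H]2OC(=O)[C@@]3(C)CCC[C@@](C)([C@@H]23)[C@@]12CC[C@@]1(COC(=O)C1)O2
F3 | step 1 | tert-butyl(dimethyl)[(2E)-penta-2,4-dien-1-yloxy]silane | C=C/C=C/CO[Si](C)(C)C(C)(C)C
F4 | step 1 | cis-fused adduct of 1 and F3 (4α-CH2OTBS, 5β-H, 10β-CH3) | COC1=C(OC)C(=O)[C@@H]2[C@H](CO[Si](C)(C)C(C)(C)C)C=CC[C@]2(C)C1=O
F5 | step 1 | cis-fused 4α-hydroxymethyl adduct | COC1=C(OC)C(=O)[C@@H]2[C@H](CO)C=CC[C@]2(C)C1=O
F6 | step 1 | cis-fused 4α-carboxylic acid (free acid of 3) | COC1=C(OC)C(=O)[C@@H]2[C@H](C(=O)O)C=CC[C@]2(C)C1=O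
F7 | step 2 | cis-fused 2,3-dihydro derivative of 3 (4α-CO2Me, 5β-H) | COC1=C(OC)C(=O)[C@@H]2[C@H](C(=O)OC)CCC[C@]2(C)C1=O
F8 | step 2 | trans-fused diketo ester (4α-CO2Me, 5α-H) | COC1=C(OC)C(=O)[C@H]2[C@H](C(=O)OC)CCC[C@]2(C)C1=O
F9 | step 2 | trans-fused 6β-hydroxy 4α-ester | COC1=C(OC)[C@@H](O)[C@H]2[C@H](C(=O)OC)CCC[C@]2(C)C1=O
F10 | step 2 | 7,8-dimethoxy-9-oxo-11,12,13,14,15,16,17,18-octanorlabd-7-en-19,6β-olide (4α-H) | COC1=C(OC)C(=O)[C@@]2(C)CCC[C@@H]3C(=O)O[C@H]1[C@H]23
F11 | step 10 | 6β-triethylsilyl ether of 8 | COC1=C(OC)[C@@H](O[Si](CC)(CC)CC)[C@H]2[C@@](C)(C(=O)OC)CCC[C@]2(C)C1=O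
F12 | step 10 | C9 tertiary carbinol from F11 and 18 (C9 epimers) | COC1=C(OC)[C@@H](O[Si](CC)(CC)CC)[C@H]2[C@@](C)(C(=O)OC)CCC[C@]2(C)C1(O)CC[C@@]1(CC=C)COC(C)(C)O1
F13 | step 10 | 6β-hydroxy-8-methoxy-7-oxo-Δ8(9) methyl ester carrying the side chain of 20 | COC1=C(CC[C@@]4(CC=C)COC(C)(C)O4)[C@@]2(C)CCC[C@](C)(C(=O)OC)[C@@H]2[C@H](O)C1=O
F14 | step 14 | (13R)-9α,13-epoxy-8β-formyloxy-7-oxolabdane-19,6β:15,16-diolide | O=CO[C@@]1(C)C(=O)[C@H]2OC(=O)[C@@]3(C)CCC[C@@](C)([C@@H]23)[C@@]12CC[C@@]1(COC(=O)C1)O2
F15 | step 14 | (13R)-9α,13-epoxy-8β-hydroxy-7-oxolabdane-19,6β:15,16-diolide | O[C@@]1(C)C(=O)[C@H]2OC(=O)[C@@]3(C)CCC[C@@](C)([C@@H]23)[C@@]12CC[C@@]1(COC(=O)C1)O2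
A1 | alternative 1 | 8β-acetoxy-9α-hydroxy-7-oxo-15,16-epoxylabda-13(16),14-dien-19,6β-olide | CC(=O)O[C@@]1(C)C(=O)[C@H]2OC(=O)[C@@]3(C)CCC[C@@](C)([C@@H]23)[C@@]1(O)CCc1ccoc1
A2 | alternative 1 | 8β-acetoxy-9α,13:15,16-diepoxy-7-oxolabd-14-en-19,6β-olide (C13 epimers) | CC(=O)O[C@@]1(C)C(=O)[C@H]2OC(=O)[C@@]3(C)CCC[C@@](C)([C@@H]23)[C@@]12CCC1(COC=C1)O2
A3 | alternative 2 | C13-spiro cyclobutanone (C14 and C16 methylenes joined through one carbonyl carbon) | CC(=O)O[C@@]1(C)C(=O)[C@H]2OC(=O)[C@@]3(C)CCC[C@@](C)([C@@H]23)[C@@]12CCC1(CC(=O)C1)O2
A4 | alternative 2 | 8β-acetoxy-9α,13-epoxy-7-oxo-14,15-dinorlabd-13(16)-en-19,6β-olide (exocyclic enol ether) | CC(=O)O[C@@]1(C)C(=O)[C@H]2OC(=O)[C@@]3(C)CCC[C@@](C)([C@@H]23)[C@@]12CCC(=C)O2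
A5 | alternative 3 | 4-{2-[(3R)-3-hydroxy-5-oxooxolan-3-yl]ethyl}-3,5-dimethylphenol | Cc1cc(O)cc(C)c1CC[C@]1(O)COC(=O)C1
A6 | alternative 3 | bis-spiro cyclohexa-2,5-dienone from A5 (3,5-dimethyl, C4 spiro to the tetrahydrofuran) | CC1=CC(=O)C=C(C)C12CC[C@@]1(COC(=O)C1)O2
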